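## Structural features

The target 21 is an achiral triaryl bis-ether of the phlorotannin type: three benzene rings, two diaryl ether oxygens and nine free phenolic hydroxyls. Ring A is a 2,4,6-trihydroxyphenyl unit bound through oxygen to C1 of ring B. Ring B has its only hydrogen at C2, hydroxyls at C3, C4 and C5, and at C6 the oxygen that leads to C1 of ring C, a 3,4,5-trihydroxyphenyl unit. There is no stereocentre, so nothing has to be set or protected against epimerisation. The pyrogallol units of rings B and C and the phloroglucinol unit of ring A oxidise easily in air, most of all under base, so the free phenols should appear only in the last step and under acidic, oxygen-free conditions. The real difficulty is regiochemical and steric. Ring B carries five contiguous oxygens of three kinds, and its C6 oxygen lies between the ring A ether at C1 and the C5 oxygen, so arylating it with a ring C electrophile would mean coupling a doubly ortho-substituted, electron-rich phenol. The key step uses the pattern of ring C instead: its ether carbon C1 sits between two CH carbons (C2 and C6), the C3 hydroxyl is meta to it, and C4 and C5 carry oxygen. That is the pattern produced when a 3,4-dialkoxy vinylketene (supplying C3 to C6) is annulated onto a terminal ynol ether (supplying C1 and C2), so the crowded ring B oxygen enters as the ynol ether oxygen and ring C is grown on it.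

## Logic of the disconnections

21 from 20. Eight O–alkyl bonds are cut (seven O–CH3 and one O–CH2CH3). Small alkyl ethers are the only masks that survive organolithium, hot base, peracid and thermolysis earlier on, and all eight fall in one operation. The forward step needs a Lewis acid that cleaves every alkyl ether, including the crowded ones on ring B, without touching the two aryl–O–aryl bonds, and it needs exclusion of air.

20 from 11 and 15. Ring C is cut at C2–C3 and C1–C6; the C3–C4 bond is broken and re-formed inside the cascade. This replaces the hindered ether formation by a ring construction: C1 and C2 come from the alkyne carbons of 11, and C3 to C6 with the C4 and C5 oxygens come from 15. A three-ring compound becomes a two-ring alkyne and a four-carbon ring. The forward step demands that the ketene carbonyl carbon bonds to the unsubstituted alkyne carbon, and that both partners survive about 80 to 110 °C.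

15 from 12 and 13. The four-membered ring is cut at C1–C2 and C3–C4, a ketene–alkyne [2+2] in reverse, passing through 14. Two purchasable two-carbon pieces result. The forward step must generate 14 slowly in an excess of 13 so that cycloaddition beats ketene oligomerisation; the polarity of the two partners fixes the regiochemistry.

11 from 8, and 8 from 7. The O–C(sp) bond is cut. The two alkyne carbons come from trichloroethylene, attached first as a dichlorovinyl group and then unveiled by double dehalogenation. Direct O-alkynylation of phenols is not general, whereas addition of a phenoxide to a small, linear chloroalkyne tolerates two ortho substituents. The forward steps demand that elimination and chlorine–lithium exchange outrun ring lithiation, and that 11 is handled cold and free of acid.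

7 from 5. The C6–O bond of ring B is traced back to a C6–CHO bond, the oxygen being inserted by aryl migration. The formyl group marks the C6 position unambiguously and also activates the neighbouring halide for the ether coupling. Direct lithiation of an A–B ether without a C6 substituent would have to choose between a ring B C–H flanked by aryloxy and methoxy and a ring A C–H flanked by two methoxy groups, and that choice cannot be relied on. The forward step demands aryl over hydride migration, which the electron-rich, doubly ortho-oxygenated ring favours.

5 from 3 and 4. The ring B C1–O bond is cut. The hindered partner 4 becomes the nucleophile and the ortho-formyl bromide 3 the electrophile, giving two single-ring pieces. The forward step needs a copper system that accepts a di-ortho-substituted phenoxide and a base that leaves the aldehyde alone.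

3 from 1. The aryl–CHO bond is cut. The two free positions of 1 are equivalent, each ortho to one methoxy group and para to another, so electrophilic formylation can give only 3. The forward step needs a Lewis acid that formylates without cleaving the neighbouring methyl ether.

## Other disconnections considered

Alternative 1: The cut is in ring B, at C1–O (towards ring A) and at C6, where the future oxygen is first a boron atom. In the forward sense a hindered lithium amide would convert 1 into 3,4,5-trimethoxybenzyne A2. The lithium salt of 4 would add at the aryne carbon remote from methoxy, and the resulting aryl anion next to methoxy would be captured by a borate ester to give 2-[2,3,4-trimethoxy-6-(2,4,6-trimethoxyphenoxy)phenyl]-4,4,5,5-tetramethyl-1,3,2-dioxaborolane A1; oxidation of the C–B bond would lead to 7.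
- In favour: it uses the same two building blocks, the direction of addition to a 3-alkoxyaryne is a dependable rule, and ether bond and oxygen site are fixed in one flask. On step economy for this stretch it is the better plan: two operations to 7 instead of three.
- Against: a hindered phenoxide is a weak aryne nucleophile and must compete with the amide base. The aryl anion can be protonated by the amine released from the base, which would give the ether without the C6 substituent. The borate must coexist with the strong base.
- Comparison: this is a polar addition–trapping cascade that addresses only the A–B portion. It competes with steps 1 to 3 of the chosen plan, not with the benzannulation, and could be spliced in front of step 4. The structural outcome is equal; the chosen formyl route rests on three well-established reactions at the cost of one more step.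

Alternative 2: Ring A is removed altogether by cutting its C2–C3 and C5–C6 bonds. The forward key step would acylate the enolate of dimethyl 3-oxopentanedioate A5 twice with dimethyl 2-[3,4,5-trimethoxy-2-(3,4,5-trimethoxyphenoxy)phenoxy]propanedioate A4. A4 would be made by O-alkylation of 3,4,5-trimethoxy-2-(3,4,5-trimethoxyphenoxy)phenol A6 with a halomalonate. Enolisation of the triketone would give dimethyl 2,4,6-trihydroxy-5-[3,4,5-trimethoxy-2-(3,4,5-trimethoxyphenoxy)phenoxy]benzene-1,3-dicarboxylate A3; saponification, double decarboxylation and cleavage of six methyl ethers would follow.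
- In favour: ring A arrives with its hydroxyls free, so the final dealkylation has six ethers instead of eight, a point on which it is better. The ring A oxygen is attached by alkylating the less hindered hydroxyl of A6, with no arylation.
- Against: A4 has an acidic C–H that the enolate of A5 would remove, which shuts down its electrophilicity. A5 self-condenses easily, and double C-acylation by a simple malonate needs forcing base. The crowded B–C ether is only moved into the synthesis of A6.
- Comparison: both plans build an arene instead of forging a hindered ether, so they are equal in concept. The chosen plan does it by a neutral thermal pericyclic cascade, this one by an anionic condensation with more competing pathways. It would need about nine steps against eight.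

Alternative 3: The cut is the C1–C2 bond of ring B. The forward key step heats 3,4-dimethoxy-4-(1-methoxyethenyl)-2-(3,4,5-trimethoxyphenoxy)cyclobut-2-en-1-one A7. A7 would be reached from a squaric diester by aryloxide exchange, addition of an α-alkoxyvinyl organolithium to the more electrophilic carbonyl and O-methylation. Ring opening to a dienylketene, six-electron closure and tautomerisation would give A6 with all five ring B oxygens in place and only the C1 hydroxyl free.
- In favour: the regiochemistry of ring B is built in, and the crowded B–C ether comes from an easy addition–elimination on the squarate. The ring-forming event is unimolecular and needs no bimolecular ketene capture; on the reliability of that event it is the equal of the chosen key step and probably the better.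
- Against: it ends at A6 with ring A still missing. Attaching ring A means coupling the C1 hydroxyl with a doubly ortho-substituted 2,4,6-trioxygenated aryl electrophile, or building ring A as in alternative 2. The organolithium addition to an unsymmetrical squarate must also be regiocontrolled.
- Comparison: it belongs to the same mechanistic family (four-electron opening, six-electron closure to a phenol) but spends the annulation on ring B. The chosen plan spends it on ring C, where it also removes the hard ether bond, and gets the A–B ether from a favourable coupling, so it is shorter overall.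

Key step: step 7

Remarks on the chemistry (assumptions):
- 1, 4, 12 and 13 are taken as purchasable, 13 as its solution in hexanes.
- The ring B C6 oxygen is introduced through a formyl group (steps 1 to 3) rather than by ortho-lithiation of an A–B ether, because such a lithiation could not be counted on to avoid the ring A C–H flanked by two methoxy groups.
- 11 is kept cold and in solution, and is used promptly. The basic methanolysis that closes step 7 is a precaution against ester formation between the product phenol and a ketene.

## Route

Step 1
Reactants: 1 5-bromo-1,2,3-trimethoxybenzene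
Product: 3 6-bromo-2,3,4-trimethoxybenzaldehyde, via α-chloro ether 2 (not isolated)
Conditions: Cl2CHOMe, TiCl4, CH2Cl2, −10→0 °C; then ice-water
Reagents that add atoms: dichloromethyl methyl ether, COC(Cl)Cl; water, O
Why: Rieche formylation; the two free positions of 1 are equivalent and each is para to one methoxy group and ortho to another, so only one aldehyde can form, and hydrolysis of α-chloro ether 2 on work-up releases the formyl group.

Step 2
Reactants: 3 6-bromo-2,3,4-trimethoxybenzaldehyde; 4 2,4,6-trimethoxyphenol
Product: 5 2,3,4-trimethoxy-6-(2,4,6-trimethoxyphenoxy)benzaldehyde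
Conditions: CuI (10 mol %), picolinic acid (20 mol %), K3PO4, DMSO, 90 °C, Ar
Reagents that add atoms: none
Why: Ullmann-type C–O coupling with a monovalent copper picolinate catalyst, a system suited to di-ortho-substituted phenols; the ortho formyl group activates the C–Br bond, and an aldehyde without α-hydrogen should tolerate anhydrous phosphate base.

Step 3
Reactants: 5 2,3,4-trimethoxy-6-(2,4,6-trimethoxyphenoxy)benzaldehyde
Product: 7 2,3,4-trimethoxy-6-(2,4,6-trimethoxyphenoxy)phenol, via aryl formate 6 (not isolated)
Conditions: mCPBA, CH2Cl2, 0 °C→rt; then K2CO3 (cat.), MeOH, rt
Reagents that add atoms: 3-chloroperoxybenzoic acid (mCPBA), OOC(=O)c1cccc(Cl)c1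
Why: Baeyer–Villiger (Dakin-type) oxidation; the electron-rich, doubly ortho-oxygenated aryl group should migrate in preference to hydride to give formate 6, which is methanolysed to the phenol, so the oxygen ends up exactly where the formyl carbon was.

Step 4
Reactants: 7 2,3,4-trimethoxy-6-(2,4,6-trimethoxyphenoxy)phenol
Product: 8 2-{[(E)-1,2-dichloroethenyl]oxy}-3,4,5-trimethoxy-1-(2,4,6-trimethoxyphenoxy)benzene
Conditions: trichloroethylene, K2CO3, DMF, 70 °C
Reagents that add atoms: trichloroethylene, ClC=C(Cl)Cl
Why: Base converts trichloroethylene into dichloroacetylene, to which the phenoxide adds in anti fashion to give the (E)-1,2-dichlorovinyl ether; the electrophile is a small linear alkyne, so the two ortho substituents of 7 should matter little.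

Step 5
Reactants: 8 2-{[(E)-1,2-dichloroethenyl]oxy}-3,4,5-trimethoxy-1-(2,4,6-trimethoxyphenoxy)benzene
Product: 11 2-(ethynyloxy)-3,4,5-trimethoxy-1-(2,4,6-trimethoxyphenoxy)benzene, via chloroethynyl ether 9 (not isolated), via lithium acetylide 10 (not isolated)
Conditions: n-BuLi (2.2 equiv), THF, −78→−40 °C; then H2O, −78→0 °C; rapid filtration through base-washed alumina
Reagents that add atoms: none
Why: Dehydrochlorination followed by chlorine–lithium exchange: the first equivalent of n-BuLi removes the vinylic hydrogen and LiCl is lost to give 9, the second converts 9 into acetylide 10, and a neutral aqueous quench gives the terminal ynol ether; both events are fast at −78 °C and should outrun ring lithiation.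

Step 6
Reactants: 12 methoxyacetyl chloride; 13 ethoxyacetylene
Product: 15 3-ethoxy-4-methoxycyclobut-2-en-1-one (racemic), via methoxyketene 14 (not isolated)
Conditions: Et3N (slow addition), 13 (2–3 equiv), Et2O, 0 °C→rt
Reagents that add atoms: none
Why: Ketene–alkyne [2+2] cycloaddition; dehydrochlorination gives methoxyketene 14, whose carbonyl carbon is attacked by the nucleophilic CH terminus of 13, placing ethoxy at C3 and methoxy at C4; the C4 stereocentre is formed racemic and is erased in step 7.

Step 7
Reactants: 11 2-(ethynyloxy)-3,4,5-trimethoxy-1-(2,4,6-trimethoxyphenoxy)benzene; 15 3-ethoxy-4-methoxycyclobut-2-en-1-one (racemic)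
Product: 20 3-ethoxy-2-methoxy-5-[2,3,4-trimethoxy-6-(2,4,6-trimethoxyphenoxy)phenoxy]phenol, via vinylketene 16 (not isolated), via vinylcyclobutenone 17 (not isolated), via dienylketene 18 (not isolated), via cyclohexadienone 19 (not isolated)
Conditions: 15 (1.5–2 equiv), PhMe, 80→110 °C, Ar; then K2CO3, MeOH, rt
Reagents that add atoms: none
Why: Danheiser benzannulation: thermal four-electron electrocyclic opening of 15, with the methoxy group rotating outward, gives dialkoxy vinylketene 16, which the ynol ether 11 captures in a regioselective [2+2] cycloaddition to give 17, forming ring C C2–C3 and C1–C6. A second, reversible four-electron opening gives dienylketene 18, whose thermal six-electron disrotatory electrocyclisation closes ring C by forming C3–C4, and tautomerisation of cyclohexadienone 19 delivers the phenol. The closest known reaction type is the benzannulation of cyclobutenones with alkoxy- and siloxyalkynes, of which 11 is an aryl member. The selectivity needed is that the ketene carbonyl carbon bonds to the terminal alkyne carbon; the oxygen lone pair polarises the alkyne so that its terminal carbon is the nucleophile and the ketene carbonyl carbon the electrophile, which puts the aryloxy group at C1 between two CH carbons and meta to the new hydroxyl. The two ortho substituents on ring B twist the ynol ether oxygen out of conjugation with the arene, which should keep the alkyne nucleophilic. No stereocentre survives, since those of 15, 17 and 19 are all lost on aromatisation. The excess of 15 allows for ketene self-reaction, and the closing methanolysis should cleave any aryl ester formed if the product phenol captures a ketene.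

Step 8
Reactants: 20 3-ethoxy-2-methoxy-5-[2,3,4-trimethoxy-6-(2,4,6-trimethoxyphenoxy)phenoxy]phenol
Product: 21 5-[2,3,4-trihydroxy-6-(2,4,6-trihydroxyphenoxy)phenoxy]benzene-1,2,3-triol
Conditions: BBr3 (12 equiv), CH2Cl2, −78 °C→rt, Ar; then H2O, 0 °C; degassed acidic work-up
Reagents that add atoms: none
Why: Lewis acid ether cleavage; boron binds each alkyl ether oxygen and bromide attacks the methyl or ethyl carbon by SN2, which should leave both aryl–O–aryl bonds intact, and the acidic, oxygen-free work-up protects the pyrogallol and phloroglucinol units.

## Compound list

1 | 5-bromo-1,2,3-trimethoxybenzene | COc1cc(Br)cc(OC)c1OC | starting material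
2 | 1-bromo-2-[chloro(methoxy)methyl]-3,4,5-trimethoxybenzene (racemic) | COC(Cl)c1c(Br)cc(OC)c(OC)c1OC | intermediate (not isolated)
3 | 6-bromo-2,3,4-trimethoxybenzaldehyde | O=Cc1c(Br)cc(OC)c(OC)c1OC | intermediate
4 | 2,4,6-trimethoxyphenol | COc1cc(OC)c(O)c(OC)c1 | starting material
5 | 2,3,4-trimethoxy-6-(2,4,6-trimethoxyphenoxy)benzaldehyde | O=Cc1c(OC)c(OC)c(OC)cc1Oc1c(OC)cc(OC)cc1OC | intermediate
6 | 2,3,4-trimethoxy-6-(2,4,6-trimethoxyphenoxy)phenyl formate | O=COc1c(OC)c(OC)c(OC)cc1Oc1c(OC)cc(OC)cc1OC | intermediate (not isolated)
7 | 2,3,4-trimethoxy-6-(2,4,6-trimethoxyphenoxy)phenol | Oc1c(OC)c(OC)c(OC)cc1Oc1c(OC)cc(OC)cc1OC | intermediate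
8 | 2-{[(E)-1,2-dichloroethenyl]oxy}-3,4,5-trimethoxy-1-(2,4,6-trimethoxyphenoxy)benzene | Cl/C=C(/Cl)Oc1c(OC)c(OC)c(OC)cc1Oc1c(OC)cc(OC)cc1OC | intermediate
9 | 2-[(chloroethynyl)oxy]-3,4,5-trimethoxy-1-(2,4,6-trimethoxyphenoxy)benzene | ClC#COc1c(OC)c(OC)c(OC)cc1Oc1c(OC)cc(OC)cc1OC | intermediate (not isolated)
10 | lithium [2,3,4-trimethoxy-6-(2,4,6-trimethoxyphenoxy)phenoxy]ethynide | [Li]C#COc1c(OC)c(OC)c(OC)cc1Oc1c(OC)cc(OC)cc1OC | intermediate (not isolated)
11 | 2-(ethynyloxy)-3,4,5-trimethoxy-1-(2,4,6-trimethoxyphenoxy)benzene | C#COc1c(OC)c(OC)c(OC)cc1Oc1c(OC)cc(OC)cc1OC | intermediate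
12 | methoxyacetyl chloride | COCC(=O)Cl | starting material
13 | ethoxyacetylene | CCOC#C | starting material
14 | methoxyketene (2-methoxyethen-1-one) | COC=C=O | intermediate (not isolated)
15 | 3-ethoxy-4-methoxycyclobut-2-en-1-one (racemic) | O=C1C=C(OCC)C1OC | intermediate
16 | (3Z)-3-ethoxy-4-methoxybuta-1,3-dien-1-one | O=C=C/C(OCC)=C/OC | intermediate (not isolated)
17 | 4-[(Z)-1-ethoxy-2-methoxyethenyl]-3-[2,3,4-trimethoxy-6-(2,4,6-trimethoxyphenoxy)phenoxy]cyclobut-2-en-1-one (racemic) | O=C1C=C(Oc2c(OC)c(OC)c(OC)cc2Oc2c(OC)cc(OC)cc2OC)C1/C(OCC)=C/OC | intermediate (not isolated)
18 | (3E,5Z)-5-ethoxy-6-methoxy-3-[2,3,4-trimethoxy-6-(2,4,6-trimethoxyphenoxy)phenoxy]hexa-1,3,5-trien-1-one | O=C=C/C(Oc1c(OC)c(OC)c(OC)cc1Oc1c(OC)cc(OC)cc1OC)=C\C(OCC)=C\OC | intermediate (not isolated)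
19 | 5-ethoxy-6-methoxy-3-[2,3,4-trimethoxy-6-(2,4,6-trimethoxyphenoxy)phenoxy]cyclohexa-2,4-dien-1-one (racemic) | O=C1C=C(Oc2c(OC)c(OC)c(OC)cc2Oc2c(OC)cc(OC)cc2OC)C=C(OCC)C1OC | intermediate (not isolated)
20 | 3-ethoxy-2-methoxy-5-[2,3,4-trimethoxy-6-(2,4,6-trimethoxyphenoxy)phenoxy]phenol | Oc1cc(Oc2c(OC)c(OC)c(OC)cc2Oc2c(OC)cc(OC)cc2OC)cc(OCC)c1OC | intermediate
21 | 5-[2,3,4-trihydroxy-6-(2,4,6-trihydroxyphenoxy)phenoxy]benzene-1,2,3-triol | Oc1cc(O)c(Oc2cc(O)c(O)c(O)c2Oc2cc(O)c(O)c(O)c2)c(O)c1 | target

## Step count and least certain steps

Total step count: 8. Longest linear sequence: 7 steps (steps 1, 2, 3, 4, 5, 7 and 8, from 1 to 21); step 6 is a one-step side branch.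

Step 7 (key step). The most likely failure is slow capture of vinylketene 16 by the alkyne. An aryl ynol ether is a weaker nucleophile than the alkyl and silyl ynol ethers usually used, and the dialkoxy ketene is a weaker electrophile than an alkyl one. Ketene self-reaction and thermal oligomerisation of 11 would then win. The fallback gives up the annulation and forms the B–C ether by direct coupling. It sets out from 7, which is coupled with 1 (CuI, picolinic acid, K3PO4, DMSO, 110 °C) to give 1,2,3-trimethoxy-5-(2,4,6-trimethoxyphenoxy)-4-(3,4,5-trimethoxyphenoxy)benzene F1. Cleavage of its nine methyl ethers with BBr3 in CH2Cl2 comes back to the route at 21. This accepts the crowded arylation that the key step was designed to avoid.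

Step 5. The terminal aryl ynol ether may be lost during isolation by hydration on acidic surfaces or by oligomerisation on concentration, because the electron-rich alkyne is protonated easily. Ring lithiation by n-BuLi is a lesser concern at −78 °C. The fallback changes the isolated species. It sets out from 8, which is treated as in step 5, but acetylide 10 is trapped with Me3SiCl to give the storable silyl-capped trimethyl{[2,3,4-trimethoxy-6-(2,4,6-trimethoxyphenoxy)phenoxy]ethynyl}silane F2. F2 is desilylated with K2CO3 in MeOH immediately before the benzannulation, and the solution of 11 is used directly, which rejoins the route at 11.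

Step 2. Coupling of the di-ortho-substituted phenoxide may be slow, so that reduction of the C–Br bond and oxidative degradation of the electron-rich phenoxide compete. The fallback replaces copper catalysis by nucleophilic aromatic substitution. 5-Fluoro-1,2,3-trimethoxybenzene F3 is lithiated between fluorine and methoxy (n-BuLi, THF, −78 °C) and formylated with DMF to give 6-fluoro-2,3,4-trimethoxybenzaldehyde F4. The fallback sets out from 4, which displaces fluoride from F4 (K2CO3, DMF, 110 °C) through an adduct stabilised by the ortho formyl group, and rejoins the route at 5.

Step 8. Cleavage of eight ethers may stop short at the crowded ring B methoxy groups or the ethyl ether, and the free polyphenol may oxidise during chromatography. The fallback changes the isolation to capture and release. It sets out from 20: the crude product of the BBr3 reaction is acetylated (Ac2O, pyridine) to 5-{2,3,4-tris(acetyloxy)-6-[2,4,6-tris(acetyloxy)phenoxy]phenoxy}benzene-1,2,3-triyl triacetate F5. F5 is stable to air and can be separated from under-dealkylated material on silica. Acid methanolysis (HCl, MeOH, Ar) then returns to the route at 21.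

## Further compounds

F1 | step 7 | 1,2,3-trimethoxy-5-(2,4,6-trimethoxyphenoxy)-4-(3,4,5-trimethoxyphenoxy)benzene | COc1cc(Oc2c(OC)c(OC)c(OC)cc2Oc2c(OC)cc(OC)cc2OC)cc(OC)c1OC
F2 | step 5 | trimethyl{[2,3,4-trimethoxy-6-(2,4,6-trimethoxyphenoxy)phenoxy]ethynyl}silane | C[Si](C)(C)C#COc1c(OC)c(OC)c(OC)cc1Oc1c(OC)cc(OC)cc1OC
F3 | step 2 | 5-fluoro-1,2,3-trimethoxybenzene | COc1cc(F)cc(OC)c1OC
F4 | step 2 | 6-fluoro-2,3,4-trimethoxybenzaldehyde | O=Cc1c(F)cc(OC)c(OC)c1OC
F5 | step 8 | 5-{2,3,4-tris(acetyloxy)-6-[2,4,6-tris(acetyloxy)phenoxy]phenoxy}benzene-1,2,3-triyl triacetate | CC(=O)Oc1cc(OC(C)=O)c(Oc2cc(OC(C)=O)c(OC(C)=O)c(OC(C)=O)c2Oc2cc(OC(C)=O)c(OC(C)=O)c(OC(C)=O)c2)c(OC(C)=O)c1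
A1 | alternative 1 | 2-[2,3,4-trimethoxy-6-(2,4,6-trimethoxyphenoxy)phenyl]-4,4,5,5-tetramethyl-1,3,2-dioxaborolane | COc1cc(OC)c(Oc2cc(OC)c(OC)c(OC)c2B3OC(C)(C)C(C)(C)O3)c(OC)c1
A2 | alternative 1 | 3,4,5-trimethoxybenzyne | COC1=C(OC)C(OC)=CC#C1
A3 | alternative 2 | dimethyl 2,4,6-trihydroxy-5-[3,4,5-trimethoxy-2-(3,4,5-trimethoxyphenoxy)phenoxy]benzene-1,3-dicarboxylate | COC(=O)c1c(O)c(C(=O)OC)c(O)c(Oc2cc(OC)c(OC)c(OC)c2Oc2cc(OC)c(OC)c(OC)c2)c1O
A4 | alternative 2 | dimethyl 2-[3,4,5-trimethoxy-2-(3,4,5-trimethoxyphenoxy)phenoxy]propanedioate | COC(=O)C(Oc1cc(OC)c(OC)c(OC)c1Oc1cc(OC)c(OC)c(OC)c1)C(=O)OC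
A5 | alternative 2 | dimethyl 3-oxopentanedioate | COC(=O)CC(=O)CC(=O)OC
A6 | alternative 3 | 3,4,5-trimethoxy-2-(3,4,5-trimethoxyphenoxy)phenol | Oc1cc(OC)c(OC)c(OC)c1Oc1cc(OC)c(OC)c(OC)c1
A7 | alternative 3 | 3,4-dimethoxy-4-(1-methoxyethenyl)-2-(3,4,5-trimethoxyphenoxy)cyclobut-2-en-1-one (racemic) | C=C(OC)C1(OC)C(OC)=C(Oc2cc(OC)c(OC)c(OC)c2)C1=O
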